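**Retrosynthetic overview**

1. The last bond is the (E)-C1′=C2′ alkene of the side chain, made by cross-metathesis of vinyl lactone 14 with diester olefin 21 (from methyl (R)-lactate by Felkin–Anh vinyl addition).
2. 14 comes from tricyclic lactone 11 by acetal removal and one-carbon olefination of the C-2 hydroxymethyl group.
3. Key disconnection (furo[3,2-b]pyranone numbering O1, C2, C3, C3a, O4, C5, C6, C7, C7a): the δ-lactone ring is opened at C6–C7 and at O4–C3a. This removes an O–C(=O)–CH2 acetate unit (ketene acetal 8) and leaves aldehyde–mesylate 6; forward, a Mukaiyama aldol addition and an SN2 lactonization run in one flask.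
4. Enabling feature: C7, C7a and C3a form a 1,3-dielectrophile on the oxolane ring (aldehyde carbon on C7a; on C3a a mesylate trans to that arm and trans to O-3), matched to the 1,3-O,C-dinucleophile. Rear-side attack from the face of the arm inverts C3a, which gives the cis ring fusion and turns the trans (gluco) pattern into the all-cis oxolane.
5. Ring order: the oxolane ring is taken intact from 2,5-anhydro-D-glucitol (1); a temporary 1,3-dioxane acetal ring is formed in step 1 and removed in step 8; the δ-lactone ring is closed last, in step 7.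

Key step: step 7

Remark: 2,5-anhydro-D-glucitol (1), trimethylsilyl acetate (7) and methyl (R)-lactate (15) are taken as purchasable; 1 already holds three of the four oxolane stereocentres, and only its C-4 has to be inverted.

**Step 1**
Reactants: 1 2,5-anhydro-D-glucitol
Product: 2 2,5-anhydro-1,3-O-isopropylidene-D-glucitol
Conditions: 2,2-dimethoxypropane, TsOH (cat.), DMF, 23 °C
Reagents that add atoms: 2,2-dimethoxypropane, COC(C)(C)OC
Why: Acid-catalysed transacetalization should select the only cis-related 1,3-diol pair (O-1 on the C-2 arm and O-3, same face of the oxolane) as a six-membered isopropylidene acetal, leaving free exactly the two hydroxyls (O-4 and O-6) that the annulation needs.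

**Step 2**
Reactants: 2 2,5-anhydro-1,3-O-isopropylidene-D-glucitol
Product: 3 2,5-anhydro-6-O-(tert-butyldimethylsilyl)-1,3-O-isopropylidene-D-glucitol
Conditions: TBSCl, imidazole, CH2Cl2, 0 °C
Reagents that add atoms: tert-butyldimethylsilyl chloride, CC(C)(C)[Si](C)(C)Cl
Why: Silylation with a bulky chlorosilane is kinetically selective for the primary 6-OH over the hindered secondary 4-OH.

**Step 3**
Reactants: 3 2,5-anhydro-6-O-(tert-butyldimethylsilyl)-1,3-O-isopropylidene-D-glucitol
Product: 4 2,5-anhydro-6-O-(tert-butyldimethylsilyl)-1,3-O-isopropylidene-4-O-methanesulfonyl-D-glucitol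
Conditions: MsCl, Et3N, CH2Cl2, 0 °C
Reagents that add atoms: methanesulfonyl chloride, CS(=O)(=O)Cl
Why: Sulfonylation of the remaining secondary alcohol (O–S bond formation, retention at carbon) places the leaving group on the face opposite to the C-5 arm.

**Step 4**
Reactants: 4 2,5-anhydro-6-O-(tert-butyldimethylsilyl)-1,3-O-isopropylidene-4-O-methanesulfonyl-D-glucitol
Product: 5 2,5-anhydro-1,3-O-isopropylidene-4-O-methanesulfonyl-D-glucitol
Conditions: HF·pyridine, pyridine, THF, 0 °C
Reagents that add atoms: none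
Why: Fluoride-mediated Si–O cleavage under buffered acidic conditions should free the primary alcohol without touching the mesylate or the acetal.

**Step 5**
Reactants: 5 2,5-anhydro-1,3-O-isopropylidene-4-O-methanesulfonyl-D-glucitol
Product: 6 2,5-anhydro-4,6-O-isopropylidene-3-O-methanesulfonyl-aldehydo-L-gulose (the C-6 aldehyde of 5)
Conditions: Dess–Martin periodinane, CH2Cl2, 0 → 23 °C; used crude
Reagents that add atoms: none
Why: Dess–Martin oxidation is non-basic, so the β-mesyloxy aldehyde should form without E1cB elimination or epimerization of the α-alkoxy centre.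

**Step 6**
Reactants: 7 trimethylsilyl acetate
Product: 8 1,1-bis(trimethylsilyloxy)ethene
Conditions: lithium diisopropylamide, THF, −78 °C; TMSCl; distillation
Reagents that add atoms: chlorotrimethylsilane, C[Si](C)(C)Cl
Why: O-silylation of the lithium enolate of the silyl ester (enolate trapping) gives the bis-silyl ketene acetal, the synthetic equivalent of the acetic acid dianion.

**Step 7**
Reactants: 6 2,5-anhydro-4,6-O-isopropylidene-3-O-methanesulfonyl-aldehydo-L-gulose; 8 1,1-bis(trimethylsilyloxy)ethene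
Product: 11 3,2′-O-isopropylidene acetal of (2S,3R,3aR,7R,7aR)-3,7-dihydroxy-2-(hydroxymethyl)hexahydro-5H-furo[3,2-b]pyran-5-one, via silyl ester aldolate 9 (not isolated), via cesium carboxylate 10 (not isolated)
Conditions: BF3·OEt2, CH2Cl2, −78 °C; then CsF, H2O (3 equiv), DMF, −78 → 60 °C, same flask
Reagents that add atoms: none
Why: BF3-bound aldehyde 6 is attacked by ketene acetal 8 in an open transition state (Mukaiyama aldol addition) to give silyl ester 9; fluoride then frees cesium carboxylate 10, whose oxygen displaces the ring mesylate from the rear (intramolecular SN2 O-alkylation), so that C6–C7 and O4–C3a are both formed in one flask. The closest known reaction types are the BF3-mediated Felkin–Anh-selective addition of silyl ketene acetals to α-alkoxy aldehydes and the lactonization of carboxylates onto secondary sulfonates with inversion, as used for configurational inversion in carbohydrate chemistry. The δ-lactone ring closes in the 6-exo-tet mode. C-7 is set by Felkin–Anh (polar, non-chelation) control from the adjacent C-7a, with the ring oxygen anti to the incoming nucleophile, which should give the 7R carbinol; C-3a is set by stereospecific inversion at the mesylate carbon. The step needs C–C bond formation before any base is present, because 6 is a β-sulfonyloxy aldehyde; the Lewis-acidic first stage and the syn arrangement of H-7a and the mesylate secure this. It also needs 6-exo O-alkylation in preference to oxetane formation by the 7-hydroxyl or elimination, which the weakly basic cesium carboxylate, held on the face opposite to the leaving group, secures.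

**Step 8**
Reactants: 11 3,2′-O-isopropylidene acetal of the dihydroxy(hydroxymethyl) furo[3,2-b]pyranone
Product: 12 (2S,3R,3aR,7R,7aR)-3,7-dihydroxy-2-(hydroxymethyl)hexahydro-5H-furo[3,2-b]pyran-5-one
Conditions: AcOH–H2O (4:1), 45 °C; evaporation
Reagents that add atoms: none
Why: Aqueous acid hydrolysis of the isopropylidene acetal; the δ-lactone and the secondary alcohols are stable to dilute acetic acid.

**Step 9**
Reactants: 12 (2S,3R,3aR,7R,7aR)-3,7-dihydroxy-2-(hydroxymethyl)hexahydro-5H-furo[3,2-b]pyran-5-one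
Product: 13 3,7-dihydroxy-5-oxohexahydro-2H-furo[3,2-b]pyran-2-carbaldehyde (all five stereocentres arranged as in 12)
Conditions: TEMPO (cat.), PhI(OAc)2, CH2Cl2–MeCN, 23 °C; used crude
Reagents that add atoms: none
Why: Oxoammonium (TEMPO) oxidation is selective for the primary alcohol over the two secondary ones and should stop at the aldehyde in the absence of water.

**Step 10**
Reactants: 13 3,7-dihydroxy-5-oxohexahydro-2H-furo[3,2-b]pyran-2-carbaldehyde
Product: 14 (2S,3R,3aR,7R,7aR)-2-ethenyl-3,7-dihydroxyhexahydro-5H-furo[3,2-b]pyran-5-one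
Conditions: Zn, CH2Br2, TiCl4, THF–CH2Cl2, 0 → 23 °C
Reagents that add atoms: dibromomethane, BrCBr
Why: Takai–Lombardo methylenation (gem-dimetallic CH2 reagent) is non-basic and spares lactone carbonyls, so the base-sensitive β-hydroxy lactone and the epimerizable α-alkoxy aldehyde centre should survive.

**Step 11**
Reactants: 15 methyl (R)-lactate
Product: 16 methyl (2R)-2-[(tert-butyldiphenylsilyl)oxy]propanoate
Conditions: TBDPSCl, imidazole, DMF, 23 °C
Reagents that add atoms: tert-butyldiphenylsilyl chloride, CC(C)(C)[Si](Cl)(c1ccccc1)c1ccccc1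
Why: Silylation of the secondary alcohol installs a bulky, non-chelating group that later enforces Felkin–Anh addition.

**Step 12**
Reactants: 16 methyl (2R)-2-[(tert-butyldiphenylsilyl)oxy]propanoate
Product: 17 (2R)-2-[(tert-butyldiphenylsilyl)oxy]propanal
Conditions: diisobutylaluminium hydride, CH2Cl2, −78 °C; Rochelle salt work-up
Reagents that add atoms: none
Why: Partial ester reduction stops at the aldehyde because the tetrahedral aluminate is stable at low temperature, and the α-centre is not racemized.

**Step 13**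
Reactants: 17 (2R)-2-[(tert-butyldiphenylsilyl)oxy]propanal
Product: 18 (3S,4R)-4-[(tert-butyldiphenylsilyl)oxy]pent-1-en-3-ol
Conditions: vinylmagnesium bromide, THF–Et2O, −78 °C; aq. NH4Cl
Reagents that add atoms: vinylmagnesium bromide, C=C[Mg]Br
Why: Grignard addition under Felkin–Anh (non-chelation) control by the bulky α-silyloxy group should favour the anti (3S,4R) alcohol; the syn isomer is removed by chromatography.

**Step 14**
Reactants: 18 (3S,4R)-4-[(tert-butyldiphenylsilyl)oxy]pent-1-en-3-ol
Product: 19 (3S,4R)-4-[(tert-butyldiphenylsilyl)oxy]pent-1-en-3-yl benzoate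
Conditions: BzCl, pyridine, DMAP (cat.), CH2Cl2, 0 → 23 °C
Reagents that add atoms: benzoyl chloride, O=C(Cl)c1ccccc1
Why: Nucleophile-catalysed acylation fixes the benzoate on the allylic oxygen while the other oxygen is still silylated, which differentiates the two esters of the target.

**Step 15**
Reactants: 19 (3S,4R)-4-[(tert-butyldiphenylsilyl)oxy]pent-1-en-3-yl benzoate
Product: 20 (3S,4R)-4-hydroxypent-1-en-3-yl benzoate
Conditions: HF·pyridine, pyridine, THF, 0 → 23 °C
Reagents that add atoms: none
Why: Acidic fluoride desilylation frees O-4 without the 1,2-benzoyl migration that an alkoxide formed under basic fluoride could cause.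

**Step 16**
Reactants: 20 (3S,4R)-4-hydroxypent-1-en-3-yl benzoate
Product: 21 (3S,4R)-4-acetoxypent-1-en-3-yl benzoate
Conditions: Ac2O, pyridine, DMAP (cat.), CH2Cl2, 23 °C
Reagents that add atoms: acetic anhydride, CC(=O)OC(C)=O
Why: Acetylation of the only free alcohol completes the differentiated diester.

**Step 17**
Reactants: 14 (2S,3R,3aR,7R,7aR)-2-ethenyl-3,7-dihydroxyhexahydro-5H-furo[3,2-b]pyran-5-one; 21 (3S,4R)-4-acetoxypent-1-en-3-yl benzoate
Product: 22 (2S,3R,3aR,7R,7aR)-2-[(1E,3S,4R)-4-acetoxy-3-(benzoyloxy)pent-1-en-1-yl]-3,7-dihydroxyhexahydro-5H-furo[3,2-b]pyran-5-one (target)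
Conditions: second-generation Hoveyda–Grubbs catalyst [RuCl2(H2IMes)(=CH-C6H4-2-OiPr)] (10 mol %), 21 (3 equiv), CH2Cl2, 40 °C
Reagents that add atoms: none
Why: Olefin cross-metathesis between two allylically oxygenated terminal alkenes that homodimerize slowly should favour the cross product and, under thermodynamic control, the E-alkene; the ruthenium carbene tolerates free hydroxyls, lactone and esters.

**Compound list**

1 | 2,5-anhydro-D-glucitol [(2R,3S,4S,5S)-2,5-bis(hydroxymethyl)oxolane-3,4-diol] | OC[C@@H]1O[C@H](CO)[C@@H](O)[C@@H]1O | starting material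
2 | 2,5-anhydro-1,3-O-isopropylidene-D-glucitol | CC1(C)OC[C@@H]2O[C@H](CO)[C@@H](O)[C@@H]2O1 | intermediate
3 | 2,5-anhydro-6-O-(tert-butyldimethylsilyl)-1,3-O-isopropylidene-D-glucitol | CC1(C)OC[C@@H]2O[C@H](CO[Si](C)(C)C(C)(C)C)[C@@H](O)[C@@H]2O1 | intermediate
4 | 2,5-anhydro-6-O-(tert-butyldimethylsilyl)-1,3-O-isopropylidene-4-O-methanesulfonyl-D-glucitol | CC1(C)OC[C@@H]2O[C@H](CO[Si](C)(C)C(C)(C)C)[C@@H](OS(C)(=O)=O)[C@@H]2O1 | intermediate
5 | 2,5-anhydro-1,3-O-isopropylidene-4-O-methanesulfonyl-D-glucitol | CC1(C)OC[C@@H]2O[C@H](CO)[C@@H](OS(C)(=O)=O)[C@@H]2O1 | intermediate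
6 | 2,5-anhydro-4,6-O-isopropylidene-3-O-methanesulfonyl-aldehydo-L-gulose | CC1(C)OC[C@@H]2O[C@H](C=O)[C@@H](OS(C)(=O)=O)[C@@H]2O1 | intermediate
7 | trimethylsilyl acetate | CC(=O)O[Si](C)(C)C | starting material
8 | 1,1-bis(trimethylsilyloxy)ethene | C=C(O[Si](C)(C)C)O[Si](C)(C)C | intermediate
9 | silyl ester aldolate: trimethylsilyl ester of the (3R) aldol adduct of 6, carbinol oxygen as O-BF2 | CC1(C)OC[C@@H]2O[C@H]([C@H](OB(F)F)CC(=O)O[Si](C)(C)C)[C@@H](OS(C)(=O)=O)[C@@H]2O1 | intermediate
10 | cesium carboxylate: cesium (3R)-3-hydroxypropanoate carrying at C-3 the mesylated, acetal-protected oxolane of 6 | [Cs+].CC1(C)OC[C@@H]2O[C@H]([C@H](O)CC(=O)[O-])[C@@H](OS(C)(=O)=O)[C@@H]2O1 | intermediate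
11 | 3,2′-O-isopropylidene acetal of (2S,3R,3aR,7R,7aR)-3,7-dihydroxy-2-(hydroxymethyl)hexahydro-5H-furo[3,2-b]pyran-5-one | CC1(C)OC[C@@H]2O[C@H]3[C@H](OC(=O)C[C@H]3O)[C@@H]2O1 | intermediate
12 | (2S,3R,3aR,7R,7aR)-3,7-dihydroxy-2-(hydroxymethyl)hexahydro-5H-furo[3,2-b]pyran-5-one | OC[C@@H]1O[C@H]2[C@H](OC(=O)C[C@H]2O)[C@@H]1O | intermediate
13 | 3,7-dihydroxy-5-oxohexahydro-2H-furo[3,2-b]pyran-2-carbaldehyde, stereocentres arranged as in 12 | O=C[C@@H]1O[C@H]2[C@H](OC(=O)C[C@H]2O)[C@@H]1O | intermediate
14 | (2S,3R,3aR,7R,7aR)-2-ethenyl-3,7-dihydroxyhexahydro-5H-furo[3,2-b]pyran-5-one | C=C[C@@H]1O[C@H]2[C@H](OC(=O)C[C@H]2O)[C@@H]1O | intermediate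
15 | methyl (R)-lactate | C[C@@H](O)C(=O)OC | starting material
16 | methyl (2R)-2-[(tert-butyldiphenylsilyl)oxy]propanoate | C[C@@H](O[Si](c1ccccc1)(c1ccccc1)C(C)(C)C)C(=O)OC | intermediate
17 | (2R)-2-[(tert-butyldiphenylsilyl)oxy]propanal | C[C@@H](O[Si](c1ccccc1)(c1ccccc1)C(C)(C)C)C=O | intermediate
18 | (3S,4R)-4-[(tert-butyldiphenylsilyl)oxy]pent-1-en-3-ol | C[C@@H](O[Si](c1ccccc1)(c1ccccc1)C(C)(C)C)[C@@H](O)C=C | intermediate
19 | (3S,4R)-4-[(tert-butyldiphenylsilyl)oxy]pent-1-en-3-yl benzoate | C[C@@H](O[Si](c1ccccc1)(c1ccccc1)C(C)(C)C)[C@@H](OC(=O)c1ccccc1)C=C | intermediate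
20 | (3S,4R)-4-hydroxypent-1-en-3-yl benzoate | C[C@@H](O)[C@@H](OC(=O)c1ccccc1)C=C | intermediate
21 | (3S,4R)-4-acetoxypent-1-en-3-yl benzoate | CC(=O)O[C@H](C)[C@H](C=C)OC(=O)c1ccccc1 | intermediate
22 | (2S,3R,3aR,7R,7aR)-2-[(1E,3S,4R)-4-acetoxy-3-(benzoyloxy)pent-1-en-1-yl]-3,7-dihydroxyhexahydro-5H-furo[3,2-b]pyran-5-one | CC(=O)O[C@H](C)[C@H](/C=C/[C@@H]1O[C@H]2[C@H](OC(=O)C[C@H]2O)[C@@H]1O)OC(=O)c1ccccc1 | target

**Step count and risks**

Total step count: 17. Longest linear sequence: 10 steps (steps 1–5, 7–10 and 17, from 1).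

Steps most likely to fail:

Step 7. Facial selectivity in the aldol addition may be poor, because the mesylate-bearing β-carbon and the acetal ring can erode Felkin–Anh control, and the sensitive β-mesyloxy aldehyde may be partly lost. The fallback separates the two bond formations and sets the carbinol by reagent control. It sets out from 6: allylation with B-allyldiisopinocampheylborane (the enantiomer matched to the 7R carbinol; Et2O, −78 °C, NaBO3 work-up) should give homoallylic alcohol F1. Ozonolysis (O3, CH2Cl2, −78 °C; PPh3) should give β-hydroxy aldehyde F2, and chlorite oxidation (NaClO2, NaH2PO4, 2-methylbut-2-ene, tBuOH–H2O) hydroxy acid F3. Cs2CO3 in DMF at 60 °C converts F3 through carboxylate 10 into lactone 11, where the route is rejoined.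

Step 10. The unprotected hydroxy aldehyde 13 may be masked as a hydrate or as a bridged hemiacetal with the 7-hydroxyl, or may epimerize at C-2 in contact with the Lewis-acidic titanium reagent, so that methylenation stalls. The fallback masks the secondary alcohols and uses ylide chemistry. It sets out from 12: TESCl and imidazole give tris(triethylsilyl) ether F4. Swern conditions (oxalyl chloride, DMSO; Et3N, −78 °C) oxidize the primary silyl ether directly to bis-silylated aldehyde F5. Wittig methylenation (Ph3P=CH2, THF, −78 → 0 °C) gives bis-silylated vinyl lactone F6, and HF·pyridine returns 14.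

Step 17. Cross-metathesis between two hindered, allylically oxygenated olefins may be slow, with homodimerization of 21, catalyst decay or incomplete E selectivity. The fallback builds the alkene by chromium-mediated chemistry instead. It sets out from 12 and passes through F4 and F5 of the preceding fallback. Takai iodo-olefination of F5 (CrCl2, CHI3, THF) should give (E)-vinyl iodide F7. Nozaki–Hiyama–Kishi coupling of F7 with aldehyde 17 (CrCl2, NiCl2 cat., DMSO) should give allylic alcohol F8, with the same Felkin–Anh sense as in step 13. Benzoylation (BzCl, pyridine) gives benzoate F9, and HF·pyridine removes all three silyl groups to give triol benzoate F10. Lipase-catalysed acetylation (Candida antarctica lipase B, vinyl acetate) of the unhindered acyclic methyl carbinol should then give 22.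

**Further compounds**

F1 | step 7 | homoallylic alcohol: (R)-allyl carbinol from 6, oxolane, acetal and mesylate unchanged | CC1(C)OC[C@@H]2O[C@H]([C@H](O)CC=C)[C@@H](OS(C)(=O)=O)[C@@H]2O1
F2 | step 7 | β-hydroxy aldehyde from ozonolysis of F1 | CC1(C)OC[C@@H]2O[C@H]([C@H](O)CC=O)[C@@H](OS(C)(=O)=O)[C@@H]2O1
F3 | step 7 | hydroxy acid (free acid of 10) | CC1(C)OC[C@@H]2O[C@H]([C@H](O)CC(=O)O)[C@@H](OS(C)(=O)=O)[C@@H]2O1
F4 | step 10 | tris(triethylsilyl) ether of 12 | CC[Si](CC)(CC)OC[C@@H]1O[C@H]2[C@H](OC(=O)C[C@H]2O[Si](CC)(CC)CC)[C@@H]1O[Si](CC)(CC)CC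
F5 | step 10 | 3,7-bis-O-(triethylsilyl) ether of aldehyde 13 | O=C[C@@H]1O[C@H]2[C@H](OC(=O)C[C@H]2O[Si](CC)(CC)CC)[C@@H]1O[Si](CC)(CC)CC
F6 | step 10 | 3,7-bis-O-(triethylsilyl) ether of vinyl lactone 14 | C=C[C@@H]1O[C@H]2[C@H](OC(=O)C[C@H]2O[Si](CC)(CC)CC)[C@@H]1O[Si](CC)(CC)CC
F7 | step 17 | (E)-2-iodoethenyl analogue of F6 | I/C=C/[C@@H]1O[C@H]2[C@H](OC(=O)C[C@H]2O[Si](CC)(CC)CC)[C@@H]1O[Si](CC)(CC)CC
F8 | step 17 | (1E,3S,4R)-3-hydroxy-4-(tert-butyldiphenylsilyloxy)pent-1-enyl lactone, 3,7-bis-O-triethylsilyl | C[C@@H](O[Si](c1ccccc1)(c1ccccc1)C(C)(C)C)[C@@H](O)/C=C/[C@@H]1O[C@H]2[C@H](OC(=O)C[C@H]2O[Si](CC)(CC)CC)[C@@H]1O[Si](CC)(CC)CC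
F9 | step 17 | benzoate of F8 | C[C@@H](O[Si](c1ccccc1)(c1ccccc1)C(C)(C)C)[C@@H](OC(=O)c1ccccc1)/C=C/[C@@H]1O[C@H]2[C@H](OC(=O)C[C@H]2O[Si](CC)(CC)CC)[C@@H]1O[Si](CC)(CC)CC
F10 | step 17 | triol benzoate (4′-O-deacetyl target) | C[C@@H](O)[C@@H](OC(=O)c1ccccc1)/C=C/[C@@H]1O[C@H]2[C@H](OC(=O)C[C@H]2O)[C@@H]1O
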